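Ring B is built on a finished chromone instead of being carried in as a benzoyl unit. Disconnecting C2'–C3' and C1'–C6' leads back to 3,4-dimethoxyfuran and an ethynyl group on C2 of ring C. The key step exploits the pattern of ring B, a free hydroxyl on C3' next to methyl ethers on C4' and C5', with C1' bonded to C2. Cycloaddition followed by acid opening of the oxygen bridge turns the furan oxygen into the C3' hydroxyl and brings in both methoxy groups, so ring B needs no protecting group. The precursor is 3,5,7-tris(benzyloxy)-2-ethynyl-8-methoxychromen-4-one, reached from 2-methoxyresorcinol through a 2-methylchromone.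

Key step: step 11

Assumption: compounds 1, 6 and 17 are bought; 13 and 18 are racemic and lose their stereocentres in the flask in which they form; ring B is numbered C1' (bonded to C2) to C6', and the target has no stereocentre.

Step 1
Reactants: 1 2-methoxyresorcinol
Product: 2 2-methoxy-1,3-bis(methoxymethoxy)benzene
Conditions: MOMCl, i-Pr2NEt, CH2Cl2, 0 °C → rt
Reagents that add atoms: chloromethyl methyl ether, COCCl
Why: O-alkylation of both phenols with the reactive α-chloro ether (Williamson-type acetal ether formation) is routine, and the MOM groups later direct the ring lithiation and come off under acid that spares benzyl ethers.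

Step 2
Reactants: 2 2-methoxy-1,3-bis(methoxymethoxy)benzene
Product: 4 4-methoxy-3,5-bis(methoxymethoxy)phenol, via aryl pinacol boronate 3 (not isolated)
Conditions: [Ir(OMe)(cod)]2 (cat.), 4,4'-di-tert-butyl-2,2'-bipyridine, B2pin2, THF, 80 °C; then aq. NaOH, H2O2, 0 °C → rt
Reagents that add atoms: hydrogen peroxide, OO; bis(pinacolato)diboron, CC1(C)OB(OC1(C)C)B1OC(C)(C)C(C)(C)O1 (boron held only in 3)
Why: Iridium-catalysed aromatic C–H borylation is governed by steric access and should therefore take place only at C5, the one C–H without an ortho substituent, and basic peroxide oxidation of the C–B bond then gives the phenol without harming the acetals.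

Step 3
Reactants: 4 4-methoxy-3,5-bis(methoxymethoxy)phenol
Product: 5 5-(benzyloxy)-2-methoxy-1,3-bis(methoxymethoxy)benzene
Conditions: BnBr, K2CO3, DMF, rt
Reagents that add atoms: benzyl bromide, BrCc1ccccc1
Why: Williamson ether synthesis on the only free phenol should be clean, and the benzyl ether marks the oxygen that becomes O5 of ring A.

Step 4
Reactants: 6 benzyloxyacetyl chloride
Product: 7 2-(benzyloxy)-N-methoxy-N-methylacetamide
Conditions: MeNHOMe·HCl, Et3N, CH2Cl2, 0 °C → rt
Reagents that add atoms: N,O-dimethylhydroxylamine hydrochloride, CNOC.Cl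
Why: N-acylation of the hydroxylamine by the acid chloride (Weinreb amide formation) is a standard amide synthesis.

Step 5
Reactants: 5 5-(benzyloxy)-2-methoxy-1,3-bis(methoxymethoxy)benzene; 7 2-(benzyloxy)-N-methoxy-N-methylacetamide
Product: 9 2-(benzyloxy)-1-[6-(benzyloxy)-3-methoxy-2,4-bis(methoxymethoxy)phenyl]ethan-1-one, via aryllithium 8 (not isolated)
Conditions: n-BuLi, THF, 0 °C; then 7, −78 → 0 °C; aq. NH4Cl
Reagents that add atoms: n-butyllithium, [Li]CCCC (lithium held only in 8)
Why: Directed ortho-metalation should occur at the ring C–H flanked by the MOM ether and the benzyl ether (the two free ring positions are equivalent), and the Weinreb ketone synthesis stops the acylation at the ketone stage.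

Step 6
Reactants: 9 2-(benzyloxy)-1-[6-(benzyloxy)-3-methoxy-2,4-bis(methoxymethoxy)phenyl]ethan-1-one
Product: 10 2-(benzyloxy)-1-[6-(benzyloxy)-2,4-dihydroxy-3-methoxyphenyl]ethan-1-one
Conditions: 3 M HCl, MeOH, 50 °C
Reagents that add atoms: none
Why: Acid-catalysed acetal exchange with methanol removes both MOM groups while benzyl ethers, the methyl ether and the α-benzyloxy ketone are stable.

Step 7
Reactants: 10 2-(benzyloxy)-1-[6-(benzyloxy)-2,4-dihydroxy-3-methoxyphenyl]ethan-1-one
Product: 11 2-(benzyloxy)-1-[4,6-bis(benzyloxy)-2-hydroxy-3-methoxyphenyl]ethan-1-one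
Conditions: BnBr (1.05 equiv), K2CO3, acetone, 50 °C
Reagents that add atoms: benzyl bromide, BrCc1ccccc1
Why: Williamson etherification should select the 4-hydroxyl, because the 2-hydroxyl is held in a hydrogen bond to the ketone and is the less acidic and less nucleophilic of the two.

Step 8
Reactants: 11 2-(benzyloxy)-1-[4,6-bis(benzyloxy)-2-hydroxy-3-methoxyphenyl]ethan-1-one
Product: 14 3,5,7-tris(benzyloxy)-8-methoxy-2-methylchromen-4-one, via aryl acetate 12 (not isolated), via 1,3-diketone 13 (not isolated)
Conditions: Ac2O, NaOAc, 150 °C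
Reagents that add atoms: acetic anhydride, CC(=O)OC(C)=O
Why: In the Kostanecki–Robinson reaction the phenol is acetylated, the acetyl group shifts to the acidic α-benzyloxy methylene carbon (Baker–Venkataraman type), and cyclodehydration through the only free phenol closes ring C with the methoxy group fixed at C8.

Step 9
Reactants: 14 3,5,7-tris(benzyloxy)-8-methoxy-2-methylchromen-4-one
Product: 15 3,5,7-tris(benzyloxy)-8-methoxy-4-oxo-4H-chromene-2-carbaldehyde
Conditions: SeO2, 1,4-dioxane/xylene, 120 °C
Reagents that add atoms: selenium dioxide, O=[Se]=O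
Why: The C2 methyl group is activated vinylogously by the C4 carbonyl, so Riley oxidation should convert it into the aldehyde, as it does with 2-methylchromones and 3-alkoxy-2-methylpyran-4-ones.

Step 10
Reactants: 15 3,5,7-tris(benzyloxy)-8-methoxy-4-oxo-4H-chromene-2-carbaldehyde
Product: 16 3,5,7-tris(benzyloxy)-2-ethynyl-8-methoxychromen-4-one
Conditions: dimethyl (1-diazo-2-oxopropyl)phosphonate, K2CO3, MeOH/THF, 0 °C → rt, short reaction time
Reagents that add atoms: dimethyl (1-diazo-2-oxopropyl)phosphonate, COP(=O)(OC)C(=[N+]=[N-])C(C)=O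
Why: Seyferth–Gilbert homologation with the Ohira–Bestmann reagent converts a non-enolisable aldehyde into the terminal alkyne under mild carbonate conditions by olefination, loss of nitrogen and 1,2-hydrogen shift.

Step 11
Reactants: 16 3,5,7-tris(benzyloxy)-2-ethynyl-8-methoxychromen-4-one; 17 3,4-dimethoxyfuran
Product: 19 3,5,7-tris(benzyloxy)-2-(3-hydroxy-4,5-dimethoxyphenyl)-8-methoxychromen-4-one, via oxanorbornadiene cycloadduct 18 (not isolated)
Conditions: 17 (5 equiv), toluene, 100 °C, sealed tube; evaporate; then BF3·OEt2 (2.5 equiv), CH2Cl2, −40 → 0 °C; aq. NaHCO3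
Reagents that add atoms: none
Why: Proposed new method: the electron-rich diene 17 should add across the terminal alkyne of 16, which is polarised through C2=C3–C4=O of ring C like a vinylogous propiolate, in a concerted (4+2) cycloaddition of normal electron demand that forms C2'–C3' and C1'–C6' and gives the 7-oxanorbornadiene 18, after which BF3 ionises one bridge C–O bond to a cyclohexadienyl cation that loses the proton on the carbon still bearing oxygen and aromatises to the phenol. The closest known reaction type is the Diels–Alder addition of furans, 3,4-dialkoxyfurans included, to acetylenic esters and ketones followed by Lewis acid isomerisation of the 7-oxanorbornadiene to a phenol, and the extension lies in an alkyne that is activated only through the chromone. Ring B is closed by intermolecular (4+2) annulation, four carbons coming from the furan and two from the alkyne, and the oxygen-bridged ring formed with it is opened again in the same flask. The bridgehead stereocentres of 18 are racemic and vanish on aromatisation, so no stereocontrol is needed, and because 17 is symmetric only one cycloadduct can form. The selectivity needed is the direction of bridge opening: the C6'–O bond must break so that oxygen stays on C3', meta to C1', and this should be favoured because the resulting cation carries its charge on C2', C4' (stabilised by its methoxy group) and C6', whereas breaking C3'–O would put charge on C1' next to the BF3-complexed, electron-poor chromone. Benzyl ethers should be inert to BF3·OEt2 at this temperature, which is why no acetal or ester protecting group is left in 16.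

Step 12
Reactants: 19 3,5,7-tris(benzyloxy)-2-(3-hydroxy-4,5-dimethoxyphenyl)-8-methoxychromen-4-one
Product: 20 3,5,7-trihydroxy-2-(3-hydroxy-4,5-dimethoxyphenyl)-8-methoxychromen-4-one
Conditions: H2 (1 atm), Pd/C, THF/MeOH, rt
Reagents that add atoms: none
Why: Catalytic hydrogenolysis cleaves the three benzyl ethers under neutral conditions that leave the methyl ethers and the flavonol C2=C3 bond intact and avoid acid-induced Wessely–Moser isomerisation of ring A.

Compound list
1 | 2-methoxyresorcinol (2-methoxybenzene-1,3-diol) | COc1c(O)cccc1O | starting material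
2 | 2-methoxy-1,3-bis(methoxymethoxy)benzene | COCOc1cccc(OCOC)c1OC | intermediate
3 | 2-[4-methoxy-3,5-bis(methoxymethoxy)phenyl]-4,4,5,5-tetramethyl-1,3,2-dioxaborolane | COCOc1cc(B2OC(C)(C)C(C)(C)O2)cc(OCOC)c1OC | intermediate
4 | 4-methoxy-3,5-bis(methoxymethoxy)phenol | COCOc1cc(O)cc(OCOC)c1OC | intermediate
5 | 5-(benzyloxy)-2-methoxy-1,3-bis(methoxymethoxy)benzene | COCOc1cc(OCc2ccccc2)cc(OCOC)c1OC | intermediate
6 | benzyloxyacetyl chloride | O=C(Cl)COCc1ccccc1 | starting material
7 | 2-(benzyloxy)-N-methoxy-N-methylacetamide | CON(C)C(=O)COCc1ccccc1 | intermediate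
8 | [6-(benzyloxy)-3-methoxy-2,4-bis(methoxymethoxy)phenyl]lithium | [Li]c1c(OCOC)c(OC)c(OCOC)cc1OCc1ccccc1 | intermediate
9 | 2-(benzyloxy)-1-[6-(benzyloxy)-3-methoxy-2,4-bis(methoxymethoxy)phenyl]ethan-1-one | O=C(COCc1ccccc1)c1c(OCOC)c(OC)c(OCOC)cc1OCc1ccccc1 | intermediate
10 | 2-(benzyloxy)-1-[6-(benzyloxy)-2,4-dihydroxy-3-methoxyphenyl]ethan-1-one | O=C(COCc1ccccc1)c1c(O)c(OC)c(O)cc1OCc1ccccc1 | intermediate
11 | 2-(benzyloxy)-1-[4,6-bis(benzyloxy)-2-hydroxy-3-methoxyphenyl]ethan-1-one | O=C(COCc1ccccc1)c1c(O)c(OC)c(OCc2ccccc2)cc1OCc1ccccc1 | intermediate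
12 | 3,5-bis(benzyloxy)-2-[(benzyloxy)acetyl]-6-methoxyphenyl acetate | CC(=O)Oc1c(OC)c(OCc2ccccc2)cc(OCc2ccccc2)c1C(=O)COCc1ccccc1 | intermediate
13 | 2-(benzyloxy)-1-[4,6-bis(benzyloxy)-2-hydroxy-3-methoxyphenyl]butane-1,3-dione (racemic) | CC(=O)C(OCc1ccccc1)C(=O)c1c(O)c(OC)c(OCc2ccccc2)cc1OCc1ccccc1 | intermediate
14 | 3,5,7-tris(benzyloxy)-8-methoxy-2-methylchromen-4-one | Cc1oc2c(OC)c(OCc3ccccc3)cc(OCc3ccccc3)c2c(=O)c1OCc1ccccc1 | intermediate
15 | 3,5,7-tris(benzyloxy)-8-methoxy-4-oxo-4H-chromene-2-carbaldehyde | O=Cc1oc2c(OC)c(OCc3ccccc3)cc(OCc3ccccc3)c2c(=O)c1OCc1ccccc1 | intermediate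
16 | 3,5,7-tris(benzyloxy)-2-ethynyl-8-methoxychromen-4-one | C#Cc1oc2c(OC)c(OCc3ccccc3)cc(OCc3ccccc3)c2c(=O)c1OCc1ccccc1 | intermediate
17 | 3,4-dimethoxyfuran | COc1cocc1OC | starting material
18 | 3,5,7-tris(benzyloxy)-2-(5,6-dimethoxy-7-oxabicyclo[2.2.1]hepta-2,5-dien-2-yl)-8-methoxychromen-4-one (racemic) | COC1=C(OC)C2OC1C=C2c1oc2c(OC)c(OCc3ccccc3)cc(OCc3ccccc3)c2c(=O)c1OCc1ccccc1 | intermediate
19 | 3,5,7-tris(benzyloxy)-2-(3-hydroxy-4,5-dimethoxyphenyl)-8-methoxychromen-4-one | COc1cc(-c2oc3c(OC)c(OCc4ccccc4)cc(OCc4ccccc4)c3c(=O)c2OCc2ccccc2)cc(O)c1OC | intermediate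
20 | 3,5,7-trihydroxy-2-(3-hydroxy-4,5-dimethoxyphenyl)-8-methoxychromen-4-one | COc1cc(-c2oc3c(OC)c(O)cc(O)c3c(=O)c2O)cc(O)c1OC | target

Total step count: 12. Longest linear sequence: 11 steps (steps 1–3 and 5–12, from 1 to 20); step 4 is a one-step side branch.

Steps most likely to fail

Step 11 (carries the label). The alkyne is activated only through the chromone, so cycloaddition may be too slow and the furan may oligomerise or add in a Michael sense before ring B closes. The bridge may also open in the wrong direction and leave the hydroxyl ortho to C1'. Fallback with known chemistry, setting out from 11 and coming back at 20, brings ring B in ready-made by a Baker–Venkataraman flavonol synthesis. Commercial methyl 3-hydroxy-4,5-dimethoxybenzoate is benzylated (BnBr, K2CO3, DMF) to methyl 3-(benzyloxy)-4,5-dimethoxybenzoate F1. Saponification (LiOH, THF/H2O) gives 3-(benzyloxy)-4,5-dimethoxybenzoic acid F2, which is converted ((COCl)2, cat. DMF, CH2Cl2) into 3-(benzyloxy)-4,5-dimethoxybenzoyl chloride F3. Ketone 11 is O-acylated with F3 (pyridine, DMAP) to 3,5-bis(benzyloxy)-2-[(benzyloxy)acetyl]-6-methoxyphenyl 3-(benzyloxy)-4,5-dimethoxybenzoate F4. Base (LiN(SiMe3)2, THF, or KOH, pyridine) should shift the aroyl group to carbon and give 2-(benzyloxy)-1-[4,6-bis(benzyloxy)-2-hydroxy-3-methoxyphenyl]-3-[3-(benzyloxy)-4,5-dimethoxyphenyl]propane-1,3-dione F5. Cyclodehydration (AcOH, cat. H2SO4) should give 3,5,7-tris(benzyloxy)-2-[3-(benzyloxy)-4,5-dimethoxyphenyl]-8-methoxychromen-4-one F6, and hydrogenolysis of its four benzyl ethers under the conditions of step 12 gives 20. Steps 8 to 11 are then not needed.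

Step 10. Methoxide may add in a conjugate sense to the newly formed chromone-activated alkyne, or open the pyranone ring, under the basic methanolic conditions. The fallback sets out from 15 and comes back at 16 by olefination and elimination without a nucleophilic base. Wittig reaction of 15 with the ylide from (bromomethyl)triphenylphosphonium bromide and NaN(SiMe3)2 (THF, −78 °C) should give (Z)-3,5,7-tris(benzyloxy)-2-(2-bromoethenyl)-8-methoxychromen-4-one F7. Anti-dehydrobromination with DBU (MeCN, rt to 60 °C) then gives 16.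

Step 9. Over-oxidation to the carboxylic acid, incomplete conversion at temperatures the benzyl ethers tolerate, and carry-over of selenium that would poison the palladium catalyst of step 12 are the likely problems. The fallback sets out from 14 and comes back at 15. Condensation of the activated methyl group with N,N-dimethylformamide dimethyl acetal (DMF, 130 °C) should give (E)-3,5,7-tris(benzyloxy)-2-[2-(dimethylamino)ethenyl]-8-methoxychromen-4-one F8. Oxidative cleavage of the enamine double bond with NaIO4 (THF/H2O, rt) then gives 15.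

Further compounds
F1 | step 11 | methyl 3-(benzyloxy)-4,5-dimethoxybenzoate | COC(=O)c1cc(OC)c(OC)c(OCc2ccccc2)c1
F2 | step 11 | 3-(benzyloxy)-4,5-dimethoxybenzoic acid | OC(=O)c1cc(OC)c(OC)c(OCc2ccccc2)c1
F3 | step 11 | 3-(benzyloxy)-4,5-dimethoxybenzoyl chloride | ClC(=O)c1cc(OC)c(OC)c(OCc2ccccc2)c1
F4 | step 11 | 3,5-bis(benzyloxy)-2-[(benzyloxy)acetyl]-6-methoxyphenyl 3-(benzyloxy)-4,5-dimethoxybenzoate | O=C(Oc1c(OC)c(OCc2ccccc2)cc(OCc2ccccc2)c1C(=O)COCc1ccccc1)c1cc(OC)c(OC)c(OCc2ccccc2)c1
F5 | step 11 | 2-(benzyloxy)-1-[4,6-bis(benzyloxy)-2-hydroxy-3-methoxyphenyl]-3-[3-(benzyloxy)-4,5-dimethoxyphenyl]propane-1,3-dione (racemic) | O=C(c1cc(OC)c(OC)c(OCc2ccccc2)c1)C(OCc1ccccc1)C(=O)c1c(O)c(OC)c(OCc2ccccc2)cc1OCc1ccccc1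
F6 | step 11 | 3,5,7-tris(benzyloxy)-2-[3-(benzyloxy)-4,5-dimethoxyphenyl]-8-methoxychromen-4-one | COc1cc(-c2oc3c(OC)c(OCc4ccccc4)cc(OCc4ccccc4)c3c(=O)c2OCc2ccccc2)cc(OCc2ccccc2)c1OC
F7 | step 10 | (Z)-3,5,7-tris(benzyloxy)-2-(2-bromoethenyl)-8-methoxychromen-4-one | Br/C=C\c1oc2c(OC)c(OCc3ccccc3)cc(OCc3ccccc3)c2c(=O)c1OCc1ccccc1
F8 | step 9 | (E)-3,5,7-tris(benzyloxy)-2-[2-(dimethylamino)ethenyl]-8-methoxychromen-4-one | CN(C)/C=C/c1oc2c(OC)c(OCc3ccccc3)cc(OCc3ccccc3)c2c(=O)c1OCc1ccccc1
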